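If substrate falls to 5% of its charge while target stands at 38%, as in the north-east run at 3.00 min, I suspect that material waits in a store, a resting state of the substrate, and I ask first how fast that store empties.

| flask | substrate | reagent | capture agent | temperature | remark | time |
|---|---|---|---|---|---|---|
| north-east | 0.20 M | 0.50 M | 0.20 M | 55 °C | run made earlier |  |
| south-west | 0.20 M | 0.50 M | 0.28 M | 66 °C | run made earlier |  |
| north | 0.20 M | 0.50 M | 0.44 M | 55 °C | run made earlier |  |
| south-east | 0.20 M | 1 M | 0.20 M | 66 °C | run made earlier |  |
| theta | 0.20 M | 0.500 M | 0.200 M |  | everything together at the start at 30 °C, warmed to 60 °C at 5.0 min | 8.0 min |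
| alpha | 0.20 M | 0.500 M (fed, over 5.0 min) | 0.200 M |  | the addition at 30 °C, then warmed to 60 °C; the feed brings no volume worth counting | 8.0 min |
| delta | 0.20 M | 0.500 M (fed, over 5.0 min) | 0.200 M | 60 °C | all else is in the flask from the start; the feed brings no volume worth counting | 8.0 min |
| epsilon | 0.20 M (in portions, 4, over 5.0 min) | 0.500 M | 0.200 M | 60 °C | first portion at the start, last at 5.0 min | 8.0 min |
| gamma | 0.20 M | 0.500 M | 0.200 M | 60 °C | everything together at the start | 8.0 min |

| run | time / min | target / % | substrate / % |
|---|---|---|---|
| north-east | 0.500 | 5 | 30 |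
| north-east | 1.50 | 24 | 6 |
| north-east | 3.00 | 38 | 5 |
| north-east | 4.00 | 42 | 3 |
| north-east | 6.00 | 52 | 5 |
| north-east | 8.00 | 55 | 2 |
| south-west | 0.833 | 35 | 11 |
| south-west | 1.50 | 50 | 8 |
| south-west | 2.50 | 63 | 5 |
| south-west | 3.00 | 67 | 4 |
| south-west | 4.00 | 75 | 2 |
| south-west | 5.00 | 79 | 3 |
| north | 0.333 | 6 | 48 |
| north | 1.00 | 13 | 15 |
| north | 1.50 | 26 | 8 |
| north | 2.50 | 33 | 6 |
| north | 4.00 | 42 | 4 |
| north | 5.00 | 47 | 4 |
| south-east | 1.00 | 56 | 5 |
| south-east | 2.00 | 74 | 1 |
| south-east | 3.00 | 81 | 3 |
| south-east | 4.00 | 85 | 0 |
| south-east | 5.00 | 86 | 1 |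

(each reading ± 1.5 percentage points)



1. the best flask by amount of target, in percent of the substrate charged; "all alike" if 1.5 percentage points covers them all (theta / alpha / delta / epsilon / gamma / all alike)
2. amount of target at the end, in percent of the substrate charged, theta
3. amount of target at the end, in percent of the substrate charged, alpha
4. amount of target at the end, in percent of the substrate charged, delta
5. amount of target at the end, in percent of the substrate charged, epsilon
6. amount of target at the end, in percent of the substrate charged, gamma

I read the last south-east value, 86%, as the ceiling of target, and call the gap what target lacks of it. In the north-east run, at 55 °C, the gap goes from 44 percentage points at 4.00 min to 31 points at 8.00 min, which reads as a half-life of 7.92 min. In the south-west run, at 66 °C, it goes from 23 points at 2.50 min to 7 points at 5.00 min, which reads as 1.46 min. Between them on a log scale, at 60 °C, I get 3.67 min for the store half-life, the time in which the gap to the ceiling halves.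

How much enters the store? Running each gap back to the start gives 62.5% at 55 °C and 75.6% at 66 °C. On these readings the store takes more at 66 °C than at 55 °C, although the south-west run has more capture agent too; the north and north-east runs, with different capture agent at one temperature, read 42% and 42% of target at 4.00 min. So I expect a cold start to favour target. In a straight line that means 68.4% at 60 °C and, on a long extrapolation, 32.6% at 30 °C.

How many half-lives does each flask get? Gamma has 2.18, which leaves target at 70.9%. I start the clock of delta and epsilon late by half the dosing time, which gives 61.8%. Theta and alpha have 3.00 min warm on a store filled cold, with the rest counted as target already, which gives 67.5%, so gamma stays first in my reckoning.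

The forecast, holding that “Higher temperature therefore improves the branching”, names gamma as best, with 10% for theta, 15% for alpha, 62% for delta, 62% for epsilon and 68% for gamma, far lower than mine on theta.

The flasks give 58.2% for theta, 50.1% for alpha, 54.0% for delta, 63.5% for epsilon and 72.1% for gamma, so gamma is best, as I reckoned, while theta and alpha end below my figure.

    substrate ⇌ intermediate A (K = 4.10, k = 0.0360 /s, Ea = 97.0 kJ/mol, ΔH = −68.0 kJ/mol)
    substrate + reagent → intermediate B (k = 0.0580 /M/s, Ea = 66.0 kJ/mol)
    reagent + intermediate B → side product (k = 0.00100 /M/s, Ea = 71.0 kJ/mol)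
    intermediate B → target (k = 0.0220 /s, Ea = 98.0 kJ/mol)
    capture agent + intermediate B → trapped intermediate (k = 0.0100 /M/s, Ea = 52.0 kJ/mol)
    2 substrate → homo dimer A (k = 0.00990 /M/s, Ea = 61.0 kJ/mol)
    2 substrate → homo dimer B (k = 1.00 × 10⁻⁵ /M/s, Ea = 84.0 kJ/mol)
    (constants at 60 °C)

Alpha at 8.0 min lacks 32 points of the 82.3% it shows at 80.0 min, which I take as the ceiling of alpha, and at 8.0 min alpha holds 26.5% of the charge as intermediate A. The neighbour is alpha left until 20 min. The extra 12.0 min are 3.27 store half-lives, so the gap should shrink to 3.3 points, which puts target at 79.0%. That flask holds 3.48% as intermediate A and gives 78.1% of target.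

(Readings and results stem from a simulated flask from invented constants; the scatter is artificial.)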